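## Structural features

Lappaol A is a sesquilignan: a trans-α,β-dibenzyl-γ-butyrolactone (lactone C3 and C4 both R, the matairesinol pattern) whose β-benzyl arene is also the benzo ring of a 2-aryl-3-(hydroxymethyl)-7-methoxy-2,3-dihydrobenzofuran. The dihydrofuran ring (O1, C2, C3, C3a, C7a) carries two adjacent stereocentres, C2 (S, bearing the 4-hydroxy-3-methoxyphenyl group) and C3 (R, bearing CH2OH), which are trans. The lactone carries the second adjacent pair. The two pairs lie five bonds apart on opposite edges of a benzene ring (C3–C3a–C4–C5–CH2–lactone C4), so neither can steer the other. The central arene is 1,2,3,5-tetrasubstituted with a crowded contiguous edge C7(OMe)/C7a(O1)/C3a(C3). Fragile points are the lactone (epimerisable α-C–H, opened by base, reduced by hydrides), the O1–C2 bond (a benzylic aryl ether para to a phenol, prone to ionisation under acid and to hydrogenolysis) and the two oxidisable phenols. The real difficulty is the absolute configuration of C2/C3 independent of the lactone, together with telling the C3 carbinol carbon apart from the lactone carbonyl. The key step exploits the fact that C2–H is both benzylic and α to O1 while C3 carries a carbon that can be a carboxylate: C2–C3 is then the bond a carbene at C3 forms by inserting into the O–CH2–Ar group of a plain vanillyl ether on the C7a oxygen, carried out last on an aryl diazoacetate that already contains the complete trans-lactone.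

## Logic of the disconnections

**19 ⇐ 18.** The two phenolic O–CH2Ph bonds are cut. The phenols must be masked through enolate, carbene and borane chemistry, and benzyl survives all of it. The forward step has to remove both groups without cleaving the O1–C2 bond.

**18 ⇐ 17 ⇐ 15 ⇐ 14.** The C3 CH2OH is traced back to a carboxyl group and C3 to its epimer; no skeletal bond is cut. A carboxyl at C3 allows C3 to be a carbene carbon and allows the trans relationship to be reached by equilibration. The demands are that the carboxyl is reduced in the presence of the lactone (hence the free acid in 17, reduced by borane) and that C3 is epimerised without touching C2 or the lactone.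

**14 ⇐ 13 (key).** The C2–C3 bond of the dihydrofuran ring is cut. C2 becomes the CH2 of an aryl benzyl ether and C3 the carbon of an aryl diazoacetate, so the whole ring with both stereocentres collapses to an ether and a diazo ester on a flat arene. The forward step must choose one of two diastereotopic benzylic hydrogens under catalyst control, in a molecule that already holds the lactone.

**13 ⇐ 11 + 12.** The aryl C3a–C3 bond (the 8–5′ bond of the lignan) is cut to an aryl iodide and a two-carbon diazo unit. The iodide sits where a commercial iodophenol places it. The coupling must keep the diazo group intact.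

**11 ⇐ 9 + 2.** The lactone Cα–CH2Ar bond is cut. The trans relationship then follows from substrate control in an enolate alkylation, which requires the β-stereocentre of 9 to be in place and enantiopure.

**9 ⇐ 7 ⇐ 6.** The lactone C–O bond and the two C–H bonds at the future lactone C4 are cut, leading to an arylidene succinate half-ester. The single stereocentre becomes the product of an asymmetric hydrogenation. The ester, not the acid, must then be reduced.

**6 ⇐ 4 + 5.** The C=C bond is cut to an aldehyde and a succinate. The condensation must give the half-ester with the two carboxyls differentiated.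

**4 ⇐ 3 + 2, and 2 ⇐ 1.** The phenolic O–CH2 bond is cut. The same bromide 2 serves twice: once as the future C2-plus-aryl unit of the dihydrobenzofuran and once as the α-benzyl group of the lactone. The ether must survive every step up to the key step.

## Other disconnections considered

**Alternative 1:** This is the first route that comes to mind, the biomimetic one. The cut removes C3–C3a and O1–C2 together. The forward key step is a one-electron oxidation (Ag2O or peroxidase/H2O2) of mono-benzyl matairesinol A1 together with coniferyl alcohol, 8–5′ radical cross-coupling and trapping of the quinone methide by the phenol, to give A2. The coupling partners meet five bonds away from the lactone stereocentres, so no facial bias can exist and A2 must form as both trans-dihydrobenzofuran diastereomers. Coniferyl radicals also prefer to couple with themselves (β–5, β–β, β–O–4), and A1 needs its own differentiated synthesis. The route is the shortest on paper but cannot deliver the single stereoisomer asked for.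

**Alternative 2:** The dihydrobenzofuran is made first by polar chemistry, cutting O1–C2 (and C2–C3 by an aldol). The forward key step is an oxazolidinone-controlled syn-aldol followed by acid-promoted closure of the phenol onto C2 through a quinone methide cation, giving aldehyde A3; Stobbe condensation, hydrogenation and enolate alkylation would then build the lactone. This needs a stoichiometric auxiliary, a ring closure that is trans only by thermodynamics, protection of the CH2OH, and carriage of the acid-sensitive ring through about six further steps of base, hydride and enolate chemistry. The count comes to roughly sixteen steps against twelve, and it is the conventional disconnection.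

**Alternative 3:** Dearomatisation: the two C–H bonds at C2 and C3 are cut, leading back to benzofuran A4. The forward key step is an asymmetric hydrogenation of the furan C2=C3 bond of A4 to give 14. That bond is tetrasubstituted, part of an aromatic ring and push–pull stabilised (aryloxy donor, ester acceptor), and asymmetric hydrogenation of benzofurans is established mainly for 2- or 3-monosubstituted cases. A4 would also cost several steps from 11, where the chosen plan needs one step to reach 13.

Key step: step 8

Assumption: the catalyst antipodes named in steps 4 and 8 are those expected by analogy with closely related substrates to give the configurations drawn; both antipodes of each are available, and the opposite one would be used if the sense of induction on these substrates were reversed.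

## Steps

**Step 1**
Reactants: 1 4-(benzyloxy)-3-methoxybenzyl alcohol
Product: 2 4-(benzyloxy)-3-methoxybenzyl bromide
Conditions: PBr3 (0.4 equiv), Et2O, 0 °C; used crude
Reagents that add atoms: phosphorus tribromide, BrP(Br)Br
Why: Conversion of a primary benzylic alcohol into the bromide by SN2 displacement on the bromophosphite; the electron-rich bromide is used within hours.

**Step 2**
Reactants: 3 5-iodovanillin (4-hydroxy-3-iodo-5-methoxybenzaldehyde); 2 4-(benzyloxy)-3-methoxybenzyl bromide
Product: 4 4-{[4-(benzyloxy)-3-methoxybenzyl]oxy}-3-iodo-5-methoxybenzaldehyde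
Conditions: K2CO3, DMF, rt
Reagents that add atoms: none
Why: Williamson ether synthesis; the phenol of 3, acidified by the para-formyl and ortho-iodo groups, should be O-alkylated cleanly by the primary benzylic bromide, and this O–CH2Ar group is the future O1–C2–aryl unit of the dihydrobenzofuran.

**Step 3**
Reactants: 4 aldehyde from step 2; 5 dimethyl succinate
Product: 6 (E)-4-(4-{[4-(benzyloxy)-3-methoxybenzyl]oxy}-3-iodo-5-methoxyphenyl)-3-(methoxycarbonyl)but-3-enoic acid
Conditions: NaOMe, MeOH, reflux; then cold 1 M HCl
Reagents that add atoms: none
Why: Stobbe condensation (aldol addition, lactonisation to the paraconate, E1cB opening) should give the half-ester with the E alkene and with the two carboxyl groups differentiated; no stereocentre is formed.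

**Step 4**
Reactants: 6 Stobbe half-ester
Product: 7 (R)-4-(4-{[4-(benzyloxy)-3-methoxybenzyl]oxy}-3-iodo-5-methoxyphenyl)-3-(methoxycarbonyl)butanoic acid
Conditions: [Rh(cod)((S,S)-Et-DuPhos)]BF4 (1 mol%), H2 (10 bar), NaOMe (10 mol%), MeOH, rt
Reagents that add atoms: none
Why: Rh(I)–bisphospholane asymmetric hydrogenation of an itaconate-type half-ester; the carboxylate binds rhodium and the C2-symmetric ligand selects the alkene face, setting the future lactone C4 as R, while the homogeneous cationic catalyst should leave the benzyl ethers and the aryl iodide untouched.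

**Step 5**
Reactants: 7 (R)-half-ester
Product: 9 (R)-4-(4-{[4-(benzyloxy)-3-methoxybenzyl]oxy}-3-iodo-5-methoxybenzyl)dihydrofuran-2(3H)-one, via hydroxy acid 8 (not isolated)
Conditions: KOH (1.0 equiv), EtOH; CaCl2, NaBH4, EtOH, −10 °C to rt; then 1 M HCl to pH 2–3, 0 °C to rt
Reagents that add atoms: none
Why: Chemoselective borohydride reduction of the ester while the carboxyl group is protected as its salt, then acid-promoted γ-lactonisation; the stereocentre is not involved and stays R.

**Step 6**
Reactants: 9 (R)-β-benzyl lactone; 2 4-(benzyloxy)-3-methoxybenzyl bromide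
Product: 11 (3R,4R)-3-[4-(benzyloxy)-3-methoxybenzyl]-4-(4-{[4-(benzyloxy)-3-methoxybenzyl]oxy}-3-iodo-5-methoxybenzyl)dihydrofuran-2(3H)-one, via lithium enolate 10 (not isolated)
Conditions: LiHMDS, THF, −78 °C; then 2, DMPU, −78 to −30 °C
Reagents that add atoms: none
Why: Lactone enolate alkylation; the bromide approaches the planar enolate anti to the C4 substituent, so the new C3 centre should be R and trans to C4 under substrate control, as is general for β-benzyl-γ-butyrolactones.

**Step 7**
Reactants: 11 iodo lactone; 12 ethyl diazoacetate
Product: 13 ethyl 2-diazo-2-(2-{[4-(benzyloxy)-3-methoxybenzyl]oxy}-5-{[(3R,4R)-4-(4-(benzyloxy)-3-methoxybenzyl)-5-oxotetrahydrofuran-3-yl]methyl}-3-methoxyphenyl)acetate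
Conditions: Pd(PPh3)4 (5 mol%), Ag2CO3 (0.5 equiv), Et3N (1.3 equiv), toluene, rt, dark
Reagents that add atoms: none
Why: Pd(0)-catalysed cross-coupling of an aryl iodide with the C–H of an acceptor diazo compound (oxidative addition, silver/amine-assisted palladation of the diazo carbon, reductive elimination with N2 retained); it forms the C3a–C3 bond at room temperature and should tolerate lactone and ethers, with no stereocentre affected.

**Step 8**
Reactants: 13 aryl diazoacetate
Product: 14 ethyl (2S,3R)-2-[4-(benzyloxy)-3-methoxyphenyl]-5-{[(3R,4R)-4-(4-(benzyloxy)-3-methoxybenzyl)-5-oxotetrahydrofuran-3-yl]methyl}-7-methoxy-2,3-dihydrobenzofuran-3-carboxylate (2,3-cis)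
Conditions: Rh2(R-PTTL)4 (2 mol%), toluene, −60 to −40 °C, slow addition of 13
Reagents that add atoms: none
Why: The chiral dirhodium carboxylate expels N2 from 13 to give a donor/acceptor rhodium carbene, which inserts into one of the two diastereotopic C–H bonds of the ortho O–CH2Ar group through a concerted, asynchronous three-centre transition state with hydride-transfer character. The closest known reaction type is the Rh(II)-carboxylate-catalysed enantioselective intramolecular 1,5-C–H insertion of aryl diazoacetates into aryl benzyl ethers, which gives cis-2-aryl-2,3-dihydrobenzofuran-3-carboxylates. One ring is closed, the dihydrofuran ring, by 1,5-insertion that forms the C2–C3 bond through a five-membered arrangement of C3, C3a, C7a, O1 and C2. C2 (S) is set by which benzylic hydrogen the phthalimido-carboxylate pocket of the catalyst accepts; this is pure catalyst control, since the lactone stereocentres are five bonds away behind the arene. C3 is set in the same transition state and is expected cis to the aryl group (3R); it is provisional and is corrected in step 9. The step needs site selectivity, diastereotopic selection and insertion over carbene dimerisation: the only C–H within five-membered reach is doubly activated (α-oxygen, electron-rich benzylic), the ether oxygen could only form a four-membered ylide, and slow addition at low temperature keeps the carbene concentration low. Because the lactone is already enantiopure, any shortfall in facial control would appear as a separable diastereomer and not as the enantiomer.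

**Step 9**
Reactants: 14 cis ester
Product: 15 ethyl (2S,3S)-2-[4-(benzyloxy)-3-methoxyphenyl]-5-{[(3R,4R)-4-(4-(benzyloxy)-3-methoxybenzyl)-5-oxotetrahydrofuran-3-yl]methyl}-7-methoxy-2,3-dihydrobenzofuran-3-carboxylate (2,3-trans)
Conditions: DBU (1 equiv), toluene, 50 °C
Reagents that add atoms: none
Why: Base-mediated epimerisation through the ester enolate at C3 (α-aryl, α-ester, the most acidic C–H) to the thermodynamically favoured trans isomer; C2 is not acidic and keeps its S configuration, and the lactone α-C–H is several pKa units less acidic and already trans.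

**Step 10**
Reactants: 15 trans ester
Product: 17 (2S,3S)-2-[4-(benzyloxy)-3-methoxyphenyl]-5-{[(3R,4R)-4-(4-(benzyloxy)-3-methoxybenzyl)-5-oxotetrahydrofuran-3-yl]methyl}-7-methoxy-2,3-dihydrobenzofuran-3-carboxylic acid, via hydroxy diacid 16 (not isolated)
Conditions: LiOH·H2O (6 equiv), THF/H2O (3:1), rt; then 1 M HCl to pH 2, rt
Reagents that add atoms: lithium hydroxide, [Li+].[OH-]
Why: Saponification; hydroxide also opens the lactone (carboxylates do not epimerise), and acidification should re-close only the γ-hydroxy acid to the five-membered lactone, leaving the C3 carboxylic acid free and so chemically distinct from the lactone carbonyl.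

**Step 11**
Reactants: 17 acid lactone
Product: 18 (3R,4R)-3-[4-(benzyloxy)-3-methoxybenzyl]-4-({(2S,3R)-2-[4-(benzyloxy)-3-methoxyphenyl]-3-(hydroxymethyl)-7-methoxy-2,3-dihydrobenzofuran-5-yl}methyl)dihydrofuran-2(3H)-one
Conditions: BH3·THF (2.5 equiv), THF, 0 °C to rt; MeOH quench
Reagents that add atoms: none
Why: Chemoselective borane reduction of a carboxylic acid through its acyloxyborane in the presence of a lactone, which reacts far more slowly with electrophilic borane at 0 °C; no stereocentre is touched (the descriptor at C3 changes to R only through the priority rules).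

**Step 12**
Reactants: 18 di-O-benzyl lappaol A
Product: 19 lappaol A, (3R,4R)-3-(4-hydroxy-3-methoxybenzyl)-4-{[(2S,3R)-2-(4-hydroxy-3-methoxyphenyl)-3-(hydroxymethyl)-7-methoxy-2,3-dihydrobenzofuran-5-yl]methyl}dihydrofuran-2(3H)-one
Conditions: H2 (1 atm), 10% Pd/C, EtOAc/EtOH, rt, stopped at full debenzylation
Reagents that add atoms: none
Why: Hydrogenolysis of two aryl benzyl ethers under mild neutral conditions; aryl O–benzyl bonds should cleave faster than the cyclic O1–C2 ether, and lactone and stereocentres are inert.

## Compound list

1 | 4-(benzyloxy)-3-methoxybenzyl alcohol | COc1cc(CO)ccc1OCc1ccccc1 | starting material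
2 | 4-(benzyloxy)-3-methoxybenzyl bromide | COc1cc(CBr)ccc1OCc1ccccc1 | intermediate
3 | 5-iodovanillin | COc1cc(C=O)cc(I)c1O | starting material
4 | 4-{[4-(benzyloxy)-3-methoxybenzyl]oxy}-3-iodo-5-methoxybenzaldehyde | COc1cc(C=O)cc(I)c1OCc1ccc(OCc2ccccc2)c(OC)c1 | intermediate
5 | dimethyl succinate | COC(=O)CCC(=O)OC | starting material
6 | (E)-Stobbe half-ester | COC(=O)/C(CC(=O)O)=C/c1cc(I)c(OCc2ccc(OCc3ccccc3)c(OC)c2)c(OC)c1 | intermediate
7 | (R)-4-aryl-3-(methoxycarbonyl)butanoic acid | COC(=O)[C@@H](CC(=O)O)Cc1cc(I)c(OCc2ccc(OCc3ccccc3)c(OC)c2)c(OC)c1 | intermediate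
8 | (R)-4-aryl-3-(hydroxymethyl)butanoic acid | OC(=O)C[C@H](CO)Cc1cc(I)c(OCc2ccc(OCc3ccccc3)c(OC)c2)c(OC)c1 | intermediate (not isolated)
9 | (R)-4-(4-{[4-(benzyloxy)-3-methoxybenzyl]oxy}-3-iodo-5-methoxybenzyl)dihydrofuran-2(3H)-one | O=C1C[C@@H](Cc2cc(I)c(OCc3ccc(OCc4ccccc4)c(OC)c3)c(OC)c2)CO1 | intermediate
10 | lithium enolate of 9 | [Li+].[O-]C1=C[C@@H](Cc2cc(I)c(OCc3ccc(OCc4ccccc4)c(OC)c3)c(OC)c2)CO1 | intermediate (not isolated)
11 | (3R,4R)-trans-dibenzyl iodo lactone | COc1cc(C[C@H]2C(=O)OC[C@@H]2Cc2cc(OC)c(OCc3ccc(OCc4ccccc4)c(OC)c3)c(I)c2)ccc1OCc1ccccc1 | intermediate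
12 | ethyl diazoacetate | CCOC(=O)C=[N+]=[N-] | starting material
13 | aryl diazoacetate bearing the (3R,4R)-lactone | COc1cc(C[C@H]2C(=O)OC[C@@H]2Cc2cc(OC)c(OCc3ccc(OCc4ccccc4)c(OC)c3)c(c2)C(=[N+]=[N-])C(=O)OCC)ccc1OCc1ccccc1 | intermediate
14 | (2S,3R)-cis-dihydrobenzofuran ethyl ester | COc1cc(C[C@H]2C(=O)OC[C@@H]2Cc2cc(OC)c3c(c2)[C@@H](C(=O)OCC)[C@@H](c2ccc(OCc4ccccc4)c(OC)c2)O3)ccc1OCc1ccccc1 | intermediate
15 | (2S,3S)-trans-dihydrobenzofuran ethyl ester | COc1cc(C[C@H]2C(=O)OC[C@@H]2Cc2cc(OC)c3c(c2)[C@H](C(=O)OCC)[C@@H](c2ccc(OCc4ccccc4)c(OC)c2)O3)ccc1OCc1ccccc1 | intermediate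
16 | ring-opened hydroxy diacid (side chain 2R,3R; dihydrobenzofuran 2S,3S) | COc1cc(C[C@@H](C(=O)O)[C@H](CO)Cc2cc(OC)c3c(c2)[C@H](C(=O)O)[C@@H](c2ccc(OCc4ccccc4)c(OC)c2)O3)ccc1OCc1ccccc1 | intermediate (not isolated)
17 | (2S,3S)-dihydrobenzofuran-3-carboxylic acid with intact (3R,4R)-lactone | COc1cc(C[C@H]2C(=O)OC[C@@H]2Cc2cc(OC)c3c(c2)[C@H](C(=O)O)[C@@H](c2ccc(OCc4ccccc4)c(OC)c2)O3)ccc1OCc1ccccc1 | intermediate
18 | di-O-benzyl lappaol A | COc1cc(C[C@H]2C(=O)OC[C@@H]2Cc2cc(OC)c3c(c2)[C@H](CO)[C@@H](c2ccc(OCc4ccccc4)c(OC)c2)O3)ccc1OCc1ccccc1 | intermediate
19 | lappaol A | COc1cc(C[C@H]2C(=O)OC[C@@H]2Cc2cc(OC)c3c(c2)[C@H](CO)[C@@H](c2ccc(O)c(OC)c2)O3)ccc1O | target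

## Step count and least certain steps

Total step count: 12. Longest linear sequence: 12 steps (1 to 19; 11 steps counted from 3).

**Step 8 (key step).** The most likely failure is insufficient discrimination between the two diastereotopic benzylic hydrogens: the 7-methoxy group twists the O–CH2Ar group out of the arene plane and may change the geometry for which the catalyst pocket is suited. Carbene dimerisation and a different sense at C2 in any trans product formed directly would further erode the ratio after step 9. The fallback replaces catalyst-only control by a covalent auxiliary; it sets out from 11 and returns at 17. Ethyl (S)-lactate and pyrrolidine would give (S)-2-hydroxy-1-(pyrrolidin-1-yl)propan-1-one F1. Acylation with glyoxylic acid chloride p-toluenesulfonylhydrazone and Et3N would give its diazoacetate, (S)-1-oxo-1-(pyrrolidin-1-yl)propan-2-yl 2-diazoacetate F2. Coupling of F2 with 11 under the conditions of step 7 would give the auxiliary aryl diazoacetate F3. The matched enantiomer of Rh2(DOSP)4 in CH2Cl2 should then give, by double stereodifferentiation, the (2S,3S)-trans dihydrobenzofuran auxiliary ester F4 directly. LiOH followed by acid, as in step 10, would release the auxiliary and give 17.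

**Step 7.** Slow oxidative addition or palladation at the ortho-alkoxy-flanked iodide, and palladium-induced loss of N2 from the product, could lower the yield. The fallback sets out from 11 and returns at 13: Pd-catalysed α-arylation with the Reformatsky reagent of ethyl bromoacetate (Pd(dba)2/XPhos, THF, 50 °C) would give the ethyl arylacetate F5, and diazo transfer with p-ABSA/DBU in MeCN would give 13.

**Step 4.** Oxidative addition of the aryl iodide to rhodium (dehalogenation) or incomplete facial selection on the E/Z mixture could occur. The fallback replaces asymmetric catalysis by resolution; it sets out from 6 and returns at 7. Hydrogenation with RhCl(PPh3)3 would give the racemic half-ester F6. Crystallisation with one enantiomer of 1-phenylethylamine (whichever gives the less soluble salt of the R acid is used) would give the salt F7, and acidification would return 7.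

**Step 11.** Competing slow reduction of the lactone by excess borane is the main concern. The fallback changes the reduction from electrophilic hydride on the free acid to nucleophilic hydride on an activated acyl group; it sets out from 17 and returns at 18. Isobutyl chloroformate and N-methylmorpholine (THF, −15 °C) would give the mixed carbonic anhydride F8, which NaBH4 in THF/H2O at −15 °C should reduce to 18 without touching the lactone.

**Step 12.** Hydrogenolytic opening of the O1–C2 benzylic aryl ether could accompany debenzylation once the C2 aryl group becomes a free phenol. The fallback is non-reductive: from 18 directly to 19 with BCl3 and pentamethylbenzene in CH2Cl2 at −78 °C, the arene scavenging the benzyl cations; no new compound is made.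

## Further compounds

F1 | step 8 | (S)-2-hydroxy-1-(pyrrolidin-1-yl)propan-1-one | C[C@H](O)C(=O)N1CCCC1
F2 | step 8 | (S)-1-oxo-1-(pyrrolidin-1-yl)propan-2-yl 2-diazoacetate | C[C@H](OC(=O)C=[N+]=[N-])C(=O)N1CCCC1
F3 | step 8 | auxiliary aryl diazoacetate (lactate pyrrolidide ester analogue of 13) | COc1cc(C[C@H]2C(=O)OC[C@@H]2Cc2cc(OC)c(OCc3ccc(OCc4ccccc4)c(OC)c3)c(c2)C(=[N+]=[N-])C(=O)O[C@@H](C)C(=O)N2CCCC2)ccc1OCc1ccccc1
F4 | step 8 | (2S,3S)-trans-dihydrobenzofuran auxiliary ester | COc1cc(C[C@H]2C(=O)OC[C@@H]2Cc2cc(OC)c3c(c2)[C@H](C(=O)O[C@@H](C)C(=O)N2CCCC2)[C@@H](c2ccc(OCc4ccccc4)c(OC)c2)O3)ccc1OCc1ccccc1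
F5 | step 7 | ethyl arylacetate (13 without the diazo group) | COc1cc(C[C@H]2C(=O)OC[C@@H]2Cc2cc(OC)c(OCc3ccc(OCc4ccccc4)c(OC)c3)c(c2)CC(=O)OCC)ccc1OCc1ccccc1
F6 | step 4 | racemic 4-aryl-3-(methoxycarbonyl)butanoic acid | COC(=O)C(CC(=O)O)Cc1cc(I)c(OCc2ccc(OCc3ccccc3)c(OC)c2)c(OC)c1
F7 | step 4 | 1-phenylethylammonium salt of the (R)-half-ester (amine stereochemistry not shown) | COC(=O)[C@@H](CC(=O)[O-])Cc1cc(I)c(OCc2ccc(OCc3ccccc3)c(OC)c2)c(OC)c1.CC([NH3+])c1ccccc1
F8 | step 11 | isobutyl mixed carbonic anhydride of 17 | COc1cc(C[C@H]2C(=O)OC[C@@H]2Cc2cc(OC)c3c(c2)[C@H](C(=O)OC(=O)OCC(C)C)[C@@H](c2ccc(OCc4ccccc4)c(OC)c2)O3)ccc1OCc1ccccc1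
F0 | step 12 | none | none
A1 | alternative 1 | (3R,4R)-3-[4-(benzyloxy)-3-methoxybenzyl]-4-(4-hydroxy-3-methoxybenzyl)dihydrofuran-2(3H)-one | COc1cc(C[C@H]2C(=O)OC[C@@H]2Cc2ccc(O)c(OC)c2)ccc1OCc1ccccc1
A2 | alternative 1 | mono-O-benzyl lappaol A as the mixture of (2S,3R) and (2R,3S) trans-dihydrobenzofuran diastereomers | COc1cc(C[C@H]2C(=O)OC[C@@H]2Cc2cc(OC)c3c(c2)C(CO)C(c2ccc(O)c(OC)c2)O3)ccc1OCc1ccccc1
A3 | alternative 2 | (2S,3R)-2-[4-(benzyloxy)-3-methoxyphenyl]-3-(hydroxymethyl)-7-methoxy-2,3-dihydrobenzofuran-5-carbaldehyde | O=Cc1cc(OC)c2c(c1)[C@H](CO)[C@@H](c1ccc(OCc3ccccc3)c(OC)c1)O2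
A4 | alternative 3 | ethyl 2-[4-(benzyloxy)-3-methoxyphenyl]-7-methoxy-5-(lactonylmethyl)benzofuran-3-carboxylate | COc1cc(C[C@H]2C(=O)OC[C@@H]2Cc2cc(OC)c3oc(-c4ccc(OCc5ccccc5)c(OC)c4)c(C(=O)OCC)c3c2)ccc1OCc1ccccc1
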